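**Strategy.** Ring A (C1–C4, C4a, C8a) is cut at C1–C8a and C4–C4a. Two features are exploited. The C1 carbinol lies β to C8 of ring B, so the C7=C8 alkene is a latent ketone. The C4 methyl is a latent vinyl terminus. An iron-hydride HAT radical–polar crossover annulation joins (S)-2-silyloxypent-4-enal to an enantiopure 4,4,5-trisubstituted cyclohexenone. H• creates the C4 radical and its methyl, Giese addition forms C4–C4a, and the resulting enolate closes C1–C8a by aldol. This sets C4, C4a, C8a and C1 in one operation. The enone comes from catalytic desymmetrisation of a Birch-derived cyclohexadienone. C2 is inverted at the end by Mitsunobu acylation.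

Key step: step 7

Remark 1 (numbering): decalin C1 = carbinol, C2 = acyloxy carbon, C3, C4 = CHMe, C4a, C5 = quaternary carbon, C6 = CH-iBu, C7=C8, C8a. β means the side of 8a-H and α the side of 4a-H. The target is 1β-OH, 2β-acyloxy, 4α-Me, 4aα-H, 5β-Me, 5α-acyl, 6α-iBu, 8aβ-H.
Remark 2 (assumption): diisobutylzinc is taken as a catalogue reagent. The phosphoramidite antipode used in step 3 is assumed to be the one that gives (1S,6S)-6; both antipodes are sold.

**Step 1**
Reactants: 1 methyl benzoate
Product: 3 methyl 1-methylcyclohexa-2,5-diene-1-carboxylate, via lithium dienolate 2 (not isolated)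
Conditions: Li, NH3(l)/THF, tBuOH (1 equiv), −78 °C; then MeI
Reagents that add atoms: iodomethane, CI
Why: Birch reductive alkylation; the ester-stabilised dienolate is methylated at the ipso carbon and no stereocentre is formed.

**Step 2**
Reactants: 3
Product: 4 methyl 1-methyl-4-oxocyclohexa-2,5-diene-1-carboxylate
Conditions: Rh2(cap)4 (1 mol %), tBuOOH (70 % aq.), K2CO3, CH2Cl2, rt
Reagents that add atoms: tert-butyl hydroperoxide, CC(C)(C)OO
Why: Catalytic allylic oxidation of the doubly allylic CH2; the quaternary carbon blocks aromatisation, so the prochiral cross-conjugated dienone should result.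

**Step 3**
Reactants: 4
Product: 6 methyl (1S,6S)-6-isobutyl-1-methyl-4-oxocyclohex-2-ene-1-carboxylate, via zinc dienolate 5 (not isolated)
Conditions: iBu2Zn, Cu(OTf)2 (2 mol %), BINOL/bis(1-phenylethyl)amine phosphoramidite (4 mol %), toluene, −25 °C; aq. NH4Cl
Reagents that add atoms: diisobutylzinc, CC(C)C[Zn]CC(C)C
Why: Cu/phosphoramidite-catalysed desymmetrising conjugate addition of a dialkylzinc to a 4,4-disubstituted cyclohexadienone; the ligand picks one enantiotopic alkene (fixing C5), and delivery anti to the effectively larger methyl, on the face of the zinc-coordinating ester, sets C6 cis to the ester.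

**Step 4**
Reactants: 7 (R)-glycidol
Product: 8 (S)-pent-4-ene-1,2-diol
Conditions: vinylMgBr (2.5 equiv), CuI (10 mol %), THF, −30 to 0 °C
Reagents that add atoms: vinylmagnesium bromide, C=C[Mg]Br
Why: Copper-catalysed epoxide opening at the terminal carbon; the chiral-pool stereocentre is untouched and only its descriptor changes.

**Step 5**
Reactants: 8
Product: 9 (S)-1,2-bis(triethylsilyloxy)pent-4-ene
Conditions: TESCl, imidazole, CH2Cl2, 0 °C to rt
Reagents that add atoms: chlorotriethylsilane, CC[Si](Cl)(CC)CC
Why: Routine bis-silylation.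

**Step 6**
Reactants: 9
Product: 10 (S)-2-(triethylsilyloxy)pent-4-enal
Conditions: (COCl)2, DMSO, CH2Cl2, −78 to −30 °C; Et3N
Reagents that add atoms: none
Why: Swern oxidation carried out directly on the silyl ether; the activated sulfonium cleaves only the unhindered primary TES ether, so the secondary TES ether and the α-stereocentre are kept.

**Step 7**
Reactants: 6 enone; 10 aldehyde
Product: 13 methyl 1β-hydroxy-2α-(triethylsilyloxy)-4α,5β-dimethyl-6α-isobutyl-8-oxo-trans-decalin-5α-carboxylate (4aα-H 8aβ-H), via secondary C4 radical 11 (not isolated), via Giese adduct enolate 12 (not isolated)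
Conditions: Fe(acac)3 (25 mol %), PhSiH3, EtOH/1,2-dichloroethane, 40 °C, slow addition of 10
Reagents that add atoms: none
Why: An Fe(III) hydride transfers H• to the terminal CH2 of the vinyl group of 10, giving nucleophilic radical 11, which adds to C4a of 6; Fe(II) then reduces the α-keto radical to enolate 12, which attacks the C1 aldehyde. The closest known reaction is the MHAT-initiated radical–polar crossover annulation of γ,δ-unsaturated aldehydes with enones, a Giese addition/aldol sequence that grew out of iron-catalysed reductive olefin coupling. Ring A closes in a 6-(enolexo)-exo-trig aldol through a chair. C4a is set by axial attack on the conformer of 6 with equatorial isobutyl and axial ester, that is, anti to the 5α-ester and trans to the 6α-isobutyl; C4 is set by the staggered transition state that places the radical's chain anti to quaternary C5 and its hydrogen over the ring, which makes the methyl 4α (equatorial). C1 and C8a are under thermodynamic control, because the aldol is reversible and C8a is enolisable, so isomers should drain to the trans-fused ketol with an all-equatorial ring A and a C1-OH···O=C8 hydrogen bond. The step needs HAT to the electron-rich alkene rather than the enone and capture of 11 before it reacts with itself; polarity matching secures the first, and a silyl ether (no activated C–H within 1,5-reach of C4) secures the second.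

**Step 8**
Reactants: 13
Product: 14 1β-TBS ether of 13
Conditions: TBSOTf, 2,6-lutidine, CH2Cl2, −78 to 0 °C
Reagents that add atoms: tert-butyldimethylsilyl triflate, CC(C)(C)[Si](C)(C)OS(=O)(=O)C(F)(F)F
Why: Silylation under weakly basic conditions blocks retro-aldol; the equatorial C1–O bond lies near the enolate plane and is poorly aligned for later E1cB loss.

**Step 9**
Reactants: 14
Product: 16 C7=C8 enol triflate, via potassium enolate 15 (not isolated)
Conditions: KHMDS, THF, −78 °C; then PhNTf2
Reagents that add atoms: N-phenylbis(trifluoromethanesulfonimide), O=S(=O)(N(c1ccccc1)S(=O)(=O)C(F)(F)F)C(F)(F)F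
Why: Kinetic deprotonation occurs at the C7 methylene rather than the hindered C8a methine, so C8a is not touched and the enolate is trapped on oxygen.

**Step 10**
Reactants: 16
Product: 17 methyl 1β-(TBSO)-2α-(TESO)-4α,5β-dimethyl-6α-isobutyl-Δ7-octalin-5α-carboxylate
Conditions: Pd(OAc)2 (5 mol %), PPh3, HCO2H, Et3N, DMF, 60 °C
Reagents that add atoms: none
Why: Palladium-catalysed formate reduction of a vinyl triflate places the C7=C8 alkene regiospecifically.

**Step 11**
Reactants: 17
Product: 19 C5 methyl ketone, via alpha-silyl ketone 18 (not isolated)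
Conditions: Me3SiCH2Li (3 equiv), pentane/THF, 0 °C to rt; then MeOH
Reagents that add atoms: (trimethylsilyl)methyllithium, C[Si](C)(C)C[Li]
Why: Acylation of Me3SiCH2Li by an ester stops after one addition, because the α-silyl ketone is enolised at once, and methanolysis removes silicon.

**Step 12**
Reactants: 19
Product: 20 β-keto dimethyl acetal (C5–C(=O)CH2CH(OMe)2)
Conditions: HC(OMe)3, BF3·OEt2, CH2Cl2, −30 °C; then 19, iPr2NEt, −78 to −20 °C
Reagents that add atoms: trimethyl orthoformate, COC(OC)OC
Why: This is α-formylation of a ketone with a preformed dialkoxycarbenium salt; the CH3 is the only enolisable position, and the β-ketoaldehyde is obtained in masked, non-acidic form.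

**Step 13**
Reactants: 20
Product: 21 2α-alcohol
Conditions: PPTS, MeOH/CH2Cl2, 0 °C to rt
Reagents that add atoms: none
Why: Mild acid methanolysis differentiates TES from TBS, and the dimethyl acetal is stable in methanol.

**Step 14**
Reactants: 22 tert-butyl acetoacetate
Product: 23 tert-butyl (E)-3-(triflyloxy)but-2-enoate
Conditions: Tf2O, aq. Me4NOH, hexanes, 5 °C
Reagents that add atoms: triflic anhydride, O=S(=O)(OS(=O)(=O)C(F)(F)F)C(F)(F)F
Why: Biphasic enol triflation of a β-keto ester; the non-chelating ammonium enolate gives the E isomer, with OTf trans to the ester.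

**Step 15**
Reactants: 23
Product: 24 1-tert-butyl 5-methyl (E)-3-methylpent-2-enedioate
Conditions: BrCH2CO2Me, Zn (TMSCl-activated), THF; then 23, Pd(PPh3)4 (5 mol %), rt
Reagents that add atoms: methyl bromoacetate, COC(=O)CBr
Why: Negishi-type coupling of a Reformatsky reagent with a vinyl triflate proceeds with retention of alkene geometry.

**Step 16**
Reactants: 24
Product: 25 (E)-5-methoxy-3-methyl-5-oxopent-2-enoic acid
Conditions: TFA, CH2Cl2, 0 °C to rt
Reagents that add atoms: none
Why: Acidolysis cleaves only the tert-butyl ester and avoids the base that would move or isomerise the double bond.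

**Step 17**
Reactants: 21; 25
Product: 26 2β-ester (1β-OTBS, acetal still in place)
Conditions: PPh3, DIAD, toluene, 0 °C to rt
Reagents that add atoms: none
Why: Mitsunobu esterification inverts C2 by SN2 (equatorial alcohol to axial ester); the rigid equatorial leaving group has no anti hydrogen for E2, and the acid reacts as a carboxylate, so no vinylketene path can shift its double bond.

**Step 18**
Reactants: 26
Product: 27 tandyukisin
Conditions: 48 % aq. HF, MeCN, 0 °C to rt
Reagents that add atoms: water, O
Why: Aqueous HF removes the TBS ether and hydrolyses the β-keto acetal in one operation, and the freed β-ketoaldehyde settles as the hydrogen-bonded (Z)-enol.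

**Compound list**
1 | methyl benzoate | COC(=O)c1ccccc1 | starting material
2 | lithium dienolate from Birch reduction | COC([O-])=C1C=CCC=C1.[Li+] | intermediate
3 | methyl 1-methylcyclohexa-2,5-diene-1-carboxylate | COC(=O)C1(C)C=CCC=C1 | intermediate
4 | methyl 1-methyl-4-oxocyclohexa-2,5-diene-1-carboxylate | COC(=O)C1(C)C=CC(=O)C=C1 | intermediate
5 | isobutylzinc dienolate | CC(C)C[Zn]OC1=C[C@H](CC(C)C)[C@](C)(C(=O)OC)C=C1 | intermediate
6 | methyl (1S,6S)-6-isobutyl-1-methyl-4-oxocyclohex-2-ene-1-carboxylate | O=C1C[C@H](CC(C)C)[C@](C)(C(=O)OC)C=C1 | intermediate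
7 | (R)-glycidol | OC[C@@H]1CO1 | starting material
8 | (S)-pent-4-ene-1,2-diol | O[C@H](CO)CC=C | intermediate
9 | (S)-1,2-bis(triethylsilyloxy)pent-4-ene | CC[Si](CC)(CC)O[C@H](CO[Si](CC)(CC)CC)CC=C | intermediate
10 | (S)-2-(triethylsilyloxy)pent-4-enal | CC[Si](CC)(CC)O[C@H](C=O)CC=C | intermediate
11 | secondary C4 radical | CC[Si](CC)(CC)O[C@H](C=O)C[CH]C | intermediate
12 | Giese adduct enolate (iron counter-ion omitted) | CC[Si](CC)(CC)O[C@H](C=O)C[C@@H](C)[C@H]2C=C([O-])C[C@H](CC(C)C)[C@]2(C)C(=O)OC | intermediate
13 | trans-fused ketol (1β-OH, 2α-OTES, 8-oxo) | CC[Si](CC)(CC)O[C@H]1C[C@@H](C)[C@H]2[C@@H](C(=O)C[C@H](CC(C)C)[C@]2(C)C(=O)OC)[C@@H]1O | intermediate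
14 | 1β-TBS ether of 13 | CC[Si](CC)(CC)O[C@H]1C[C@@H](C)[C@H]2[C@@H](C(=O)C[C@H](CC(C)C)[C@]2(C)C(=O)OC)[C@@H]1O[Si](C)(C)C(C)(C)C | intermediate
15 | potassium C7=C8 enolate | CC[Si](CC)(CC)O[C@H]1C[C@@H](C)[C@H]2[C@@H](C([O-])=C[C@H](CC(C)C)[C@]2(C)C(=O)OC)[C@@H]1O[Si](C)(C)C(C)(C)C.[K+] | intermediate
16 | C7=C8 enol triflate | CC[Si](CC)(CC)O[C@H]1C[C@@H](C)[C@H]2[C@@H](C(OS(=O)(=O)C(F)(F)F)=C[C@H](CC(C)C)[C@]2(C)C(=O)OC)[C@@H]1O[Si](C)(C)C(C)(C)C | intermediate
17 | Δ7-octalin methyl ester | CC[Si](CC)(CC)O[C@H]1C[C@@H](C)[C@H]2[C@@H](C=C[C@H](CC(C)C)[C@]2(C)C(=O)OC)[C@@H]1O[Si](C)(C)C(C)(C)C | intermediate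
18 | α-trimethylsilyl ketone | CC[Si](CC)(CC)O[C@H]1C[C@@H](C)[C@H]2[C@@H](C=C[C@H](CC(C)C)[C@]2(C)C(=O)C[Si](C)(C)C)[C@@H]1O[Si](C)(C)C(C)(C)C | intermediate
19 | C5 methyl ketone | CC[Si](CC)(CC)O[C@H]1C[C@@H](C)[C@H]2[C@@H](C=C[C@H](CC(C)C)[C@]2(C)C(C)=O)[C@@H]1O[Si](C)(C)C(C)(C)C | intermediate
20 | β-keto dimethyl acetal | CC[Si](CC)(CC)O[C@H]1C[C@@H](C)[C@H]2[C@@H](C=C[C@H](CC(C)C)[C@]2(C)C(=O)CC(OC)OC)[C@@H]1O[Si](C)(C)C(C)(C)C | intermediate
21 | 2α-alcohol | O[C@H]1C[C@@H](C)[C@H]2[C@@H](C=C[C@H](CC(C)C)[C@]2(C)C(=O)CC(OC)OC)[C@@H]1O[Si](C)(C)C(C)(C)C | intermediate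
22 | tert-butyl acetoacetate | CC(=O)CC(=O)OC(C)(C)C | starting material
23 | tert-butyl (E)-3-(triflyloxy)but-2-enoate | C/C(OS(=O)(=O)C(F)(F)F)=C\C(=O)OC(C)(C)C | intermediate
24 | 1-tert-butyl 5-methyl (E)-3-methylpent-2-enedioate | COC(=O)C/C(C)=C/C(=O)OC(C)(C)C | intermediate
25 | (E)-5-methoxy-3-methyl-5-oxopent-2-enoic acid | COC(=O)C/C(C)=C/C(=O)O | intermediate
26 | 2β-ester, 1β-OTBS, β-keto acetal | COC(=O)C/C(C)=C/C(=O)O[C@@H]1C[C@@H](C)[C@H]2[C@@H](C=C[C@H](CC(C)C)[C@]2(C)C(=O)CC(OC)OC)[C@@H]1O[Si](C)(C)C(C)(C)C | intermediate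
27 | tandyukisin | COC(=O)C/C(C)=C/C(=O)O[C@@H]1C[C@@H](C)[C@H]2[C@@H](C=C[C@H](CC(C)C)[C@]2(C)C(=O)/C=C\O)[C@@H]1O | target

**Step count.** Total: 18 steps. Longest linear sequence: 12 steps (1, 2, 3, 7, 8, 9, 10, 11, 12, 13, 17, 18).

**Steps most likely to fail**

1. **Step 7.** Four things may go wrong:
   - slow capture of a secondary radical next to the quaternary C5;
   - protonation of the enolate before the aldol;
   - kinetic closure to a cis ring fusion;
   - weak control at C4.

   Fallback: separate the two bond formations. Setting out from 9 and 6, the same iron-hydride conditions are run as a plain reductive olefin coupling to give the keto bis-silyl ether F1. Selective Swern oxidation of its primary TES ether gives the keto aldehyde F2. Ring A is then closed in a separate, fully equilibrating base-mediated aldol (DBU, CH2Cl2), which comes back to the route at 13.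

2. **Step 3.** The dienone may be attacked on the face anti to the ester instead of anti to the methyl, which would give the wrong C5/C6 relationship.
   Fallback: invert the order of the two C–C bond formations, since that opposite bias is what C4a needs. Setting out from 4 and 10, the annulation is run on the dienone to give the enone ketol F3; the isomers from the two enantiotopic alkenes are diastereomers and separable. Silylation gives F4. Stoichiometric iBu2CuLi then adds axially at C6, anti to the axial 5β-methyl of the trans-decalin, and the enolate is trapped with PhNTf2. This comes back to the route at 16.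

3. **Step 17.** Displacement at C2 may be sluggish beside the OTBS group, so that the alcohol is simply returned or the activated alcohol is consumed unproductively.
   Fallback: invert by redox and then acylate with retention. Setting out from 21, Dess–Martin oxidation gives the C2 ketone F5. L-Selectride attacks from the equatorial side to give the axial 2β-alcohol F6. F6 is esterified with 25 through a mixed anhydride (2-methyl-6-nitrobenzoic anhydride, catalytic DMAP, low temperature), which comes back to the route at 26.

**Further compounds**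
F1 | step 7 | Giese adduct, keto bis-TES ether | CC[Si](CC)(CC)O[C@H](CO[Si](CC)(CC)CC)C[C@@H](C)[C@H]2CC(=O)C[C@H](CC(C)C)[C@]2(C)C(=O)OC
F2 | step 7 | keto aldehyde | CC[Si](CC)(CC)O[C@H](C=O)C[C@@H](C)[C@H]2CC(=O)C[C@H](CC(C)C)[C@]2(C)C(=O)OC
F3 | step 3 | enone ketol from dienone annulation | CC[Si](CC)(CC)O[C@H]1C[C@@H](C)[C@H]2[C@@H](C(=O)C=C[C@]2(C)C(=O)OC)[C@@H]1O
F4 | step 3 | 1β-TBS ether of F3 | CC[Si](CC)(CC)O[C@H]1C[C@@H](C)[C@H]2[C@@H](C(=O)C=C[C@]2(C)C(=O)OC)[C@@H]1O[Si](C)(C)C(C)(C)C
F5 | step 17 | C2 ketone | O=C1C[C@@H](C)[C@H]2[C@@H](C=C[C@H](CC(C)C)[C@]2(C)C(=O)CC(OC)OC)[C@@H]1O[Si](C)(C)C(C)(C)C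
F6 | step 17 | axial 2β-alcohol | O[C@@H]1C[C@@H](C)[C@H]2[C@@H](C=C[C@H](CC(C)C)[C@]2(C)C(=O)CC(OC)OC)[C@@H]1O[Si](C)(C)C(C)(C)C
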